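(Readings and results are simulated with constants of no real substance, noise included.)

A leftover is the cheapest handle on your quick number, so take the last one: the ochre flask still held 23% of its substrate at 5.00 min.

- ochre: substrate 10 mM; enzyme 0.49 µM; the very flask that is asked about, followed so far
- flask: substrate 10 mM; enzyme 0.49 µM; time 12 min

- ochre (time / min: product / %, substrate / %): 0.417: 9, 88; 0.667: 17, 86; 1.33: 32, 68; 2.50: 51, 48; 5.00: 77, 23

(scatter of a reading: 1.5 percentage points)

1. product present at 12 min, in percent of the substrate charged
2. substrate present at 12 min, in percent of the substrate charged

Work in powers of ten and carry one quantity, the decade time, the time in which the remaining substrate falls by one power of ten. That leftover gives 7.83 min, and the reading at 2.50 min gives 7.84 min, so the readings fit a first-order fall. The asked time then spans 1.53 decades, and my own number is 2.94% of substrate. Substrate and product read 100% together at 5.00 min, so I take the remainder, 97.1%, as product.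

Your forecast is 96% of product (89% to 99%) and 3.5% of substrate (1.5% to 10%). Its substrate stands 0.56 percentage points above mine, and it states the lean of its ranges: “I therefore skew the ranges towards incomplete conversion”.

The ochre flask gave 94.0% of product and 5.97% of substrate at 12 min, inside both ranges, a mean decade time of 9.81 min, longer than the early 7.83 min.

    substrate + enzyme → product + enzyme, rate k1*[substrate]*[enzyme]/(1 + ([substrate]/Km1)) (23.8 mM, k = 14000 M⁻¹ s⁻¹)
    enzyme + product → spent catalyst (k = 0.233 M⁻¹ s⁻¹)

At 1.20 min the making of product was running with 97.4% of the enzyme still active and 69.6% of the substrate present. Enzyme meeting product then went to spent catalyst alongside it, leaving 63.6% of the enzyme at 6.00 min and 29.9% at 12.0 min, with 70.1% as spent catalyst. A neighbour flask charged with 8.3 × 10⁻⁴ mM of enzyme kept 1.06% of its substrate at 12.0 min, a mean decade time of 6.08 min, shorter than the ochre flask's 9.81 min.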